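A direct plan would join two O-benzylated aldehydes in an enantioselective crossed acyloin reaction to the (S)-α-hydroxy ketone A1, invert that carbinol with a vanillate phenol in a Mitsunobu etherification to the benzylated (R)-aryl ether A2, and end with hydrogenolysis of all benzyl groups.
Its weakest steps would be the crossed acyloin reaction, since one catalyst would have to control chemoselectivity and enantioselectivity at once without an established case;
the Mitsunobu inversion, since it would act α to an aryl ketone, where the aryloxide could enolise substrate or product;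
and the hydrogenolysis, since it would expose a reducible α-aryloxy ketone to palladium with the labile centre in place.

The new route rests on the very feature that makes the target fragile: the acidic C2–H between the C1 aryl ketone on ring A (syringyl) and the aryloxy oxygen of ring B (vanillic acid). C2 would first be made racemic and freely epimerising in an α-aryloxy β-keto ester; one dynamic kinetic transfer hydrogenation would then funnel both enantiomers into a single hydroxy ester, setting C2 and masking C1 as a carbinol. The ester would become the CH2OH group, the benzyl group would leave while no ketone is present, and a neutral benzylic dehydrogenation would return the ketone last. No acyloin coupling, no substitution at a stereocentre and no hydrogenolysis beside an α-aryloxy ketone would remain.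

Key step: step 5

Assumption: the syn sense established for dynamic transfer hydrogenation of α-alkoxy β-keto esters is taken to hold for the α-aryloxy ester of step 4; if the anti isomer were to prevail, the (R,R)-catalyst would deliver the same configuration at C2, and the carbinol centre is erased in step 8 in either case.

Step 1
Reactants: 1 acetosyringone [1-(4-hydroxy-3,5-dimethoxyphenyl)ethan-1-one]
Product: 2 1-[4-(benzyloxy)-3,5-dimethoxyphenyl]ethan-1-one
Conditions: BnBr (1.1 equiv), K2CO3 (1.5 equiv), DMF, 60 °C
Reagents that add atoms: benzyl bromide, BrCc1ccccc1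
Why: Williamson ether synthesis on the acidic para-acyl phenol, which removes the only free phenol of ring A before the enolate, bromination and phenoxide steps that follow.

Step 2
Reactants: 2 1-[4-(benzyloxy)-3,5-dimethoxyphenyl]ethan-1-one
Product: 4 ethyl 3-[4-(benzyloxy)-3,5-dimethoxyphenyl]-3-oxopropanoate, via sodium enolate 3 (not isolated)
Conditions: NaH (2.5 equiv), (EtO)2CO (3 equiv), THF, reflux; then aq. HCl, 0 °C
Reagents that add atoms: diethyl carbonate, CCOC(=O)OCC
Why: Crossed Claisen condensation of the methyl ketone enolate with the non-enolisable carbonate, driven to completion by deprotonation of the product to enolate 3, adds C3 at the ester oxidation level.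

Step 3
Reactants: 4 ethyl 3-[4-(benzyloxy)-3,5-dimethoxyphenyl]-3-oxopropanoate
Product: 5 ethyl (2RS)-3-[4-(benzyloxy)-3,5-dimethoxyphenyl]-2-bromo-3-oxopropanoate
Conditions: NBS (1.05 equiv), NH4OAc (10 mol %), Et2O, rt, dark
Reagents that add atoms: N-bromosuccinimide, O=C1CCC(=O)N1Br
Why: Electrophilic α-bromination through the enol of the β-keto ester, which is far more nucleophilic than the acyl-deactivated ring A or the benzyl ether, should give the racemic monobromide.

Step 4
Reactants: 5 ethyl (2RS)-3-[4-(benzyloxy)-3,5-dimethoxyphenyl]-2-bromo-3-oxopropanoate; 6 methyl vanillate (methyl 4-hydroxy-3-methoxybenzoate)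
Product: 7 ethyl (2RS)-3-[4-(benzyloxy)-3,5-dimethoxyphenyl]-2-[2-methoxy-4-(methoxycarbonyl)phenoxy]-3-oxopropanoate
Conditions: K2CO3 (2.2 equiv), acetone, 0 °C → rt; aq. citric acid work-up
Reagents that add atoms: none
Why: SN2 displacement of the doubly carbonyl-activated bromide by the phenoxide of 6 forms the C2–O bond to ring B with no stereochemical demand, because the product is meant to be racemic and to epimerise freely.

Step 5
Reactants: 7 ethyl (2RS)-3-[4-(benzyloxy)-3,5-dimethoxyphenyl]-2-[2-methoxy-4-(methoxycarbonyl)phenoxy]-3-oxopropanoate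
Product: 9 ethyl (2S,3R)-3-[4-(benzyloxy)-3,5-dimethoxyphenyl]-3-hydroxy-2-[2-methoxy-4-(methoxycarbonyl)phenoxy]propanoate, via enol tautomer 8 (not isolated)
Conditions: RuCl[(S,S)-TsDPEN](p-cymene) (2 mol %), HCO2H–Et3N (5:2), CH2Cl2, 30 °C
Reagents that add atoms: none
Why: Noyori–Ikariya asymmetric transfer hydrogenation run as a dynamic kinetic resolution: the ruthenium hydride formed from the precatalyst and formate delivers hydride to the ketone carbon and a proton from its N–H to the oxygen through a six-membered outer-sphere transition state, while the two enantiomers of 7 interconvert through enol 8, because C2–H lies between the aryl ketone, the ester and the aryloxy oxygen and Et3N is present. The closest known reaction type is the syn-selective transfer hydrogenation of racemic α-alkoxy β-keto esters with the same catalyst family. No ring is closed. The carbinol centre is controlled by the catalyst, whose η6-arene holds ring A by a C–H/π contact, so that the (S,S)-ligand should give the facial sense of acetophenone reduction, which is 3R here by the CIP rules; C2 follows by substrate control, since only the (2S)-enantiomer can place its C2–OAr bond anti to the incoming hydride on that face (polar Felkin–Anh arrangement), which leads to the syn isomer. The step needs ketone over ester selectivity, which formate and this catalyst secure, and epimerisation faster than reduction, which the 1,3-dicarbonyl acidity of 7 secures; the anti isomer, the only species that could erode the final ee, is a diastereomer and should be removable at acid 11. After this step C2–H is no longer α to a ketone, so the configuration is locked until the last step.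

Step 6
Reactants: 9 ethyl (2S,3R)-3-[4-(benzyloxy)-3,5-dimethoxyphenyl]-3-hydroxy-2-[2-methoxy-4-(methoxycarbonyl)phenoxy]propanoate
Product: 11 4-{[(1R,2R)-1-[4-(benzyloxy)-3,5-dimethoxyphenyl]-1,3-dihydroxypropan-2-yl]oxy}-3-methoxybenzoic acid, via methyl ester diol 10 (not isolated)
Conditions: NaBH4 (6 equiv), THF–H2O 3:1, 0 °C → rt; then LiOH·H2O (5 equiv), MeOH, 45 °C; aq. HCl to pH 3, 0 °C
Reagents that add atoms: lithium hydroxide, [Li+].[OH-]
Why: Chemoselective borohydride reduction of the ethyl ester, which is activated by its α-aryloxy and β-hydroxy groups while the electron-rich methyl benzoate is not, followed by saponification of the latter in the same flask; no bond to C2 is touched, and the descriptor changes from 2S to 2R only because CH2OH ranks below the carbinol carbon.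

Step 7
Reactants: 11 4-{[(1R,2R)-1-[4-(benzyloxy)-3,5-dimethoxyphenyl]-1,3-dihydroxypropan-2-yl]oxy}-3-methoxybenzoic acid
Product: 12 4-{[(1R,2R)-1,3-dihydroxy-1-(4-hydroxy-3,5-dimethoxyphenyl)propan-2-yl]oxy}-3-methoxybenzoic acid
Conditions: H2 (1 atm), 10% Pd/C, EtOAc–MeOH 1:1, rt, stopped after uptake of 1 equiv H2
Reagents that add atoms: none
Why: Catalytic hydrogenolysis of the aryl benzyl ether under neutral conditions frees the phenol of ring A at a stage where no ketone is present, and the unactivated secondary benzylic alcohol should survive at 1 atm and rt.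

Step 8
Reactants: 12 4-{[(1R,2R)-1,3-dihydroxy-1-(4-hydroxy-3,5-dimethoxyphenyl)propan-2-yl]oxy}-3-methoxybenzoic acid
Product: 13 4-{[(2R)-3-hydroxy-1-(4-hydroxy-3,5-dimethoxyphenyl)-1-oxopropan-2-yl]oxy}-3-methoxybenzoic acid (CNP0507417.1)
Conditions: DDQ (1.1 equiv), 1,4-dioxane, rt; filter off the hydroquinone, no basic work-up
Reagents that add atoms: none
Why: DDQ dehydrogenation of a 4-hydroxybenzylic alcohol, in which hydride abstraction from the carbinol C–H is made easy by the para-hydroxy group of ring A, should give the aryl ketone while the primary alcohol, ring B and the acid stay inert; the neutral medium should not enolise the new α-aryloxy ketone, so C2 stays (R) and the carbinol centre is erased.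

Compound list
1 | acetosyringone, 1-(4-hydroxy-3,5-dimethoxyphenyl)ethan-1-one | CC(=O)c1cc(OC)c(O)c(OC)c1 | starting material
2 | 1-[4-(benzyloxy)-3,5-dimethoxyphenyl]ethan-1-one | CC(=O)c1cc(OC)c(OCc2ccccc2)c(OC)c1 | intermediate
3 | sodium (1Z)-1-[4-(benzyloxy)-3,5-dimethoxyphenyl]-3-ethoxy-3-oxoprop-1-en-1-olate | [Na+].[O-]/C(=C\C(=O)OCC)c1cc(OC)c(OCc2ccccc2)c(OC)c1 | intermediate
4 | ethyl 3-[4-(benzyloxy)-3,5-dimethoxyphenyl]-3-oxopropanoate | CCOC(=O)CC(=O)c1cc(OC)c(OCc2ccccc2)c(OC)c1 | intermediate
5 | ethyl (2RS)-3-[4-(benzyloxy)-3,5-dimethoxyphenyl]-2-bromo-3-oxopropanoate | CCOC(=O)C(Br)C(=O)c1cc(OC)c(OCc2ccccc2)c(OC)c1 | intermediate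
6 | methyl vanillate, methyl 4-hydroxy-3-methoxybenzoate | COC(=O)c1ccc(O)c(OC)c1 | starting material
7 | ethyl (2RS)-3-[4-(benzyloxy)-3,5-dimethoxyphenyl]-2-[2-methoxy-4-(methoxycarbonyl)phenoxy]-3-oxopropanoate | CCOC(=O)C(Oc1ccc(C(=O)OC)cc1OC)C(=O)c1cc(OC)c(OCc2ccccc2)c(OC)c1 | intermediate
8 | ethyl (2E)-3-[4-(benzyloxy)-3,5-dimethoxyphenyl]-3-hydroxy-2-[2-methoxy-4-(methoxycarbonyl)phenoxy]prop-2-enoate (enol of 7) | CCOC(=O)/C(Oc1ccc(C(=O)OC)cc1OC)=C(\O)c1cc(OC)c(OCc2ccccc2)c(OC)c1 | intermediate
9 | ethyl (2S,3R)-3-[4-(benzyloxy)-3,5-dimethoxyphenyl]-3-hydroxy-2-[2-methoxy-4-(methoxycarbonyl)phenoxy]propanoate | CCOC(=O)[C@@H](Oc1ccc(C(=O)OC)cc1OC)[C@H](O)c1cc(OC)c(OCc2ccccc2)c(OC)c1 | intermediate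
10 | methyl 4-{[(1R,2R)-1-[4-(benzyloxy)-3,5-dimethoxyphenyl]-1,3-dihydroxypropan-2-yl]oxy}-3-methoxybenzoate | COC(=O)c1ccc(O[C@H](CO)[C@H](O)c2cc(OC)c(OCc3ccccc3)c(OC)c2)c(OC)c1 | intermediate
11 | 4-{[(1R,2R)-1-[4-(benzyloxy)-3,5-dimethoxyphenyl]-1,3-dihydroxypropan-2-yl]oxy}-3-methoxybenzoic acid | OC(=O)c1ccc(O[C@H](CO)[C@H](O)c2cc(OC)c(OCc3ccccc3)c(OC)c2)c(OC)c1 | intermediate
12 | 4-{[(1R,2R)-1,3-dihydroxy-1-(4-hydroxy-3,5-dimethoxyphenyl)propan-2-yl]oxy}-3-methoxybenzoic acid | OC(=O)c1ccc(O[C@H](CO)[C@H](O)c2cc(OC)c(O)c(OC)c2)c(OC)c1 | intermediate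
13 | 4-{[(2R)-3-hydroxy-1-(4-hydroxy-3,5-dimethoxyphenyl)-1-oxopropan-2-yl]oxy}-3-methoxybenzoic acid (CNP0507417.1) | COc1cc(C(=O)O)ccc1O[C@H](CO)C(=O)c1cc(OC)c(O)c(OC)c1 | target

Total step count: 8. Longest linear sequence: 8 steps, from acetosyringone 1.

Steps most likely to fail

Step 5 (key step). Reduction could outrun epimerisation at C2, or substrate control over the syn/anti sense could be weak, so that C2 would not be funnelled into one configuration. The fallback would use auxiliary control and would set out from 6. O-Alkylation of 6 with (4S)-4-benzyl-3-(bromoacetyl)-1,3-oxazolidin-2-one (K2CO3, acetone) would give methyl 4-{2-[(4S)-4-benzyl-2-oxo-1,3-oxazolidin-3-yl]-2-oxoethoxy}-3-methoxybenzoate F1. Its (Z)-boron enolate (Bu2BOTf, iPr2NEt, CH2Cl2, −78 °C) would add to commercial 4-(benzyloxy)-3,5-dimethoxybenzaldehyde in an Evans syn aldol reaction. This would give methyl 4-{[(2S,3R)-1-[(4S)-4-benzyl-2-oxo-1,3-oxazolidin-3-yl]-3-[4-(benzyloxy)-3,5-dimethoxyphenyl]-3-hydroxy-1-oxopropan-2-yl]oxy}-3-methoxybenzoate F2. Reductive removal of the auxiliary (NaBH4, THF–H2O) would return to the route at 10, which would be saponified as in step 6.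

Step 8. The electron-rich free phenol of ring A could be oxidised in competition (phenoxyl radical coupling or quinone formation) in place of clean dehydrogenation of the carbinol. The fallback would set out from 11 and change the order of events. The benzylic carbinol would be dehydrogenated while the phenol is still benzylated (DDQ, 1,4-dioxane, 50 °C) to 4-{[(2R)-1-[4-(benzyloxy)-3,5-dimethoxyphenyl]-3-hydroxy-1-oxopropan-2-yl]oxy}-3-methoxybenzoic acid F3. The benzyl ether would then be cleaved without hydrogen by BCl3 and pentamethylbenzene (CH2Cl2, −78 °C), which would return to the route at the target 13.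

Step 4. Halophilic attack of the phenoxide on bromine (reduction of the bromide back to the β-keto ester and bromination of ring B) or C-alkylation could compete with the displacement. The fallback would set out from 4 and use a carbene route. Diazo transfer (4-acetamidobenzenesulfonyl azide, Et3N, MeCN) would give ethyl 3-[4-(benzyloxy)-3,5-dimethoxyphenyl]-2-diazo-3-oxopropanoate F4. Rh2(OAc)4-catalysed O–H insertion of its carbene into the phenol of 6 (toluene, 60 °C) would return to the route at 7.

Further compounds
F1 | step 5 | methyl 4-{2-[(4S)-4-benzyl-2-oxo-1,3-oxazolidin-3-yl]-2-oxoethoxy}-3-methoxybenzoate | COC(=O)c1ccc(OCC(=O)N2[C@@H](Cc3ccccc3)COC2=O)c(OC)c1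
F2 | step 5 | methyl 4-{[(2S,3R)-1-[(4S)-4-benzyl-2-oxo-1,3-oxazolidin-3-yl]-3-[4-(benzyloxy)-3,5-dimethoxyphenyl]-3-hydroxy-1-oxopropan-2-yl]oxy}-3-methoxybenzoate | COC(=O)c1ccc(O[C@H](C(=O)N2[C@@H](Cc3ccccc3)COC2=O)[C@H](O)c2cc(OC)c(OCc3ccccc3)c(OC)c2)c(OC)c1
F3 | step 8 | 4-{[(2R)-1-[4-(benzyloxy)-3,5-dimethoxyphenyl]-3-hydroxy-1-oxopropan-2-yl]oxy}-3-methoxybenzoic acid | OC(=O)c1ccc(O[C@H](CO)C(=O)c2cc(OC)c(OCc3ccccc3)c(OC)c2)c(OC)c1
F4 | step 4 | ethyl 3-[4-(benzyloxy)-3,5-dimethoxyphenyl]-2-diazo-3-oxopropanoate | CCOC(=O)C(=[N+]=[N-])C(=O)c1cc(OC)c(OCc2ccccc2)c(OC)c1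
A1 | direct plan | (2S)-3-(benzyloxy)-1-[4-(benzyloxy)-3,5-dimethoxyphenyl]-2-hydroxypropan-1-one | O[C@@H](COCc1ccccc1)C(=O)c1cc(OC)c(OCc2ccccc2)c(OC)c1
A2 | direct plan | benzyl 4-{[(2R)-3-(benzyloxy)-1-[4-(benzyloxy)-3,5-dimethoxyphenyl]-1-oxopropan-2-yl]oxy}-3-methoxybenzoate | COc1cc(C(=O)OCc2ccccc2)ccc1O[C@H](COCc1ccccc1)C(=O)c1cc(OC)c(OCc2ccccc2)c(OC)c1
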